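**Retrosynthetic overview**
1. Target 27 ⇐ silyl ether 26 ⇐ 6α,8α-diol 23 + angelic acid (O6 acylation last); 23 ⇐ bicyclic β-methyl enone 20 by α-face epoxidation, then hydride (sets C8, then C6).
2. Key step: ring A is closed last, onto ring B, through the C4–C5 bond. A tertiary cation tethered at C10 alkylates a regiodefined enol silane, which builds the gem-dimethyl carbon and forces the cis ring fusion. The usual ring-A-first logic (chiral-pool decalin, polyene cyclisation or Diels–Alder, then side chain) is not used.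
3. Enol silane 15 ⇐ enone 11 by conjugate addition anti to the C9 chain (quaternary C10); 11 ⇐ anisole 6 by Birch reduction and catalytic asymmetric olefin isomerisation (C9).
4. Anisole 6 ⇐ 4-methoxyphenethyl Grignard + allylic bromide 3 by copper-catalysed asymmetric SN2' alkylation (C13).
5. Order of ring formation: ring B first (from the arene), ring A second.

Assumption: the SMILES is read literally (labdane numbering; A/B cis-fused with H-5 and CH3-10 both β, O-6 and HO-8 α, C-9 chain β, 13R), and the antipode of each chiral catalyst is chosen by analogy with the closest reported substrates.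

Shorthand: TIPS = triisopropylsilyl; α = ring face opposite the C10 methyl.

**Step 1**
Reactants: 1 (E)-but-2-ene-1,4-diol
Product: 2 (E)-4-(TIPS-oxy)but-2-en-1-ol
Conditions: i-Pr3SiCl (1 equiv), imidazole, 1 (3 equiv), THF/DMF, 0 °C to rt
Reagents that add atoms: triisopropylsilyl chloride CC(C)[Si](Cl)(C(C)C)C(C)C
Why: Statistical monosilylation of the symmetrical diol used in excess (silyl ether formation) gives the mono-ether; no stereocentre is involved.

**Step 2**
Reactants: 2 (E)-4-(TIPS-oxy)but-2-en-1-ol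
Product: 3 (E)-(4-bromobut-2-enyloxy)triisopropylsilane
Conditions: CBr4, PPh3, CH2Cl2, 0 °C
Reagents that add atoms: tetrabromomethane BrC(Br)(Br)Br
Why: Appel bromination converts the primary allylic alcohol into the bromide with the E alkene intact.

**Step 3**
Reactants: 4 1-(2-bromoethyl)-4-methoxybenzene; 3 (E)-(4-bromobut-2-enyloxy)triisopropylsilane
Product: 6 (R)-{[2-ethenyl-4-(4-methoxyphenyl)butyl]oxy}triisopropylsilane, via Grignard reagent 5 (not isolated)
Conditions: Mg, Et2O, rt; then 3, CuBr·SMe2 (5 mol %), (S,S)-Taniaphos (6 mol %), CH2Cl2, −78 °C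
Reagents that add atoms: none
Why: Copper-catalysed asymmetric allylic alkylation (SN2' attack of the Grignard reagent on the E-allylic bromide) gives the branched terminal alkene, and the chiral ferrocenyl diphosphine sets C13 (R).

**Step 4**
Reactants: 6 (R)-{[2-ethenyl-4-(4-methoxyphenyl)butyl]oxy}triisopropylsilane
Product: 8 4-[(3R)-3-(TIPSOCH2)pent-4-en-1-yl]cyclohex-3-en-1-one, via 1-methoxycyclohexa-1,4-diene 7 (not isolated)
Conditions: Li, NH3(l), THF, t-BuOH, −78 °C; then (CO2H)2, MeOH/H2O, rt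
Reagents that add atoms: water O
Why: Birch reduction leaves the two donor-substituted carbons sp2, and mild oxalic acid hydrolysis of the enol ether gives the unconjugated β,γ-enone; the silyl ether and isolated vinyl group are inert to both.

**Step 5**
Reactants: 8 4-[(3R)-3-(TIPSOCH2)pent-4-en-1-yl]cyclohex-3-en-1-one
Product: 9 (4S)-4-[(3R)-3-(TIPSOCH2)pent-4-en-1-yl]cyclohex-2-en-1-one
Conditions: cinchona-derived primary–tertiary diamine catalyst (10 mol %), carboxylic acid co-catalyst, toluene, −25 °C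
Reagents that add atoms: none
Why: Amine-catalysed enantioselective olefin isomerisation: the primary amine forms a dienamine and the protonated quinuclidine delivers the proton to one face of the γ-carbon, which sets C9 (S here) under catalyst control.

**Step 6**
Reactants: 9 (4S)-4-[(3R)-3-(TIPSOCH2)pent-4-en-1-yl]cyclohex-2-en-1-one
Product: 11 (4S)-3-methyl-4-[(3R)-3-(TIPSOCH2)pent-4-en-1-yl]cyclohex-2-en-1-one, via lithium enolate 10 (not isolated)
Conditions: Me2CuLi (MeLi, CuI), Et2O, −78 to −20 °C; then PhS(Cl)=NtBu, THF, −78 °C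
Reagents that add atoms: methyllithium [Li]C (as Me2CuLi)
Why: Gilman cuprate 1,4-addition followed by Mukaiyama dehydrogenation of the enolate re-forms the enone with the C20 methyl on C10; the transient C10 centre is erased and C9 is not touched.

**Step 7**
Reactants: 12 5-bromo-2-methylpent-2-ene
Product: 13 5-bromo-2-methoxy-2-methylpentane
Conditions: MeOH, H2SO4 (cat.), 40 °C
Reagents that add atoms: methanol CO
Why: Acid-catalysed Markovnikov addition of methanol to the trisubstituted alkene gives the tertiary methyl ether, a latent tertiary cation that tolerates Grignard formation.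

**Step 8**
Reactants: 11 (4S)-3-methyl-4-[(3R)-3-(TIPSOCH2)pent-4-en-1-yl]cyclohex-2-en-1-one; 13 5-bromo-2-methoxy-2-methylpentane
Product: 15 {[(3R,4S)-3-(4-methoxy-4-methylpentyl)-3-methyl-4-[(3R)-3-(TIPSOCH2)pent-4-en-1-yl]cyclohex-1-en-1-yl]oxy}trimethylsilane, via Grignard reagent 14 (not isolated)
Conditions: 13, Mg, THF; then CuBr·SMe2 (10 mol %), Me3SiCl, HMPA, 11, THF, −78 °C; Et3N, pentane work-up
Reagents that add atoms: chlorotrimethylsilane C[Si](C)(C)Cl
Why: Copper-catalysed, Me3SiCl-accelerated conjugate addition enters anti to the C9 side chain, so the new chain is trans to it and the C10 methyl cis (quaternary C10), and the enolate is trapped regiospecifically toward C5.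

**Step 9**
Reactants: 15 {[(3R,4S)-3-(4-methoxy-4-methylpentyl)-3-methyl-4-[(3R)-3-(TIPSOCH2)pent-4-en-1-yl]cyclohex-1-en-1-yl]oxy}trimethylsilane
Product: 16 cis-fused ketone (4S,4aR,8aR)-4a,8,8-trimethyl-4-[(3R)-3-(TIPSOCH2)pent-4-en-1-yl]octahydronaphthalen-1(2H)-one
Conditions: TiCl4 (1.1 equiv), CH2Cl2, −78 °C; aq. NaHCO3 quench at −78 °C
Reagents that add atoms: none
Why: Proposed new method: TiCl4 ionises the tertiary methyl ether to the C4 cation, which is captured intramolecularly by C5 of the regiodefined enol silane; because the tether hangs from C10 and attack must be perpendicular to the enol plane, only the cis ring fusion is reachable, which sets C5 and the gem-dimethyl C4 in one event; the closest known reactions are the intermolecular Reetz α-tert-alkylation of silyl enol ethers with tertiary halides and enol-terminated cation–olefin cyclisations.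

**Step 10**
Reactants: 16 cis-fused ketone (4S,4aR,8aR)-4a,8,8-trimethyl-4-[(3R)-3-(TIPSOCH2)pent-4-en-1-yl]octahydronaphthalen-1(2H)-one
Product: 18 (4S,4aR,8aR)-4a,8,8-trimethyl-4-[(3R)-3-(TIPSOCH2)pent-4-en-1-yl]-4a,5,6,7,8,8a-hexahydronaphthalen-1(4H)-one, via lithium enolate 17 (not isolated)
Conditions: LDA, THF, −78 °C; then PhS(Cl)=NtBu, −78 °C
Reagents that add atoms: none
Why: Kinetic deprotonation takes place at the open C7 methylene (the C5–H lies between two quaternary carbons, so the cis fusion is not disturbed) and Mukaiyama dehydrogenation gives the C7=C8 enone, the only enone possible.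

**Step 11**
Reactants: 18 (4S,4aR,8aR)-4a,8,8-trimethyl-4-[(3R)-3-(TIPSOCH2)pent-4-en-1-yl]-4a,5,6,7,8,8a-hexahydronaphthalen-1(4H)-one
Product: 20 (4S,4aR,8aR)-3,4a,8,8-tetramethyl-4-[(3R)-3-(TIPSOCH2)pent-4-en-1-yl]-4a,5,6,7,8,8a-hexahydronaphthalen-1(4H)-one, via lithium enolate 19 (not isolated)
Conditions: Me2CuLi (MeLi, CuI), Et2O, −78 to −20 °C; then PhS(Cl)=NtBu, THF, −78 °C
Reagents that add atoms: methyllithium [Li]C (as Me2CuLi)
Why: Cuprate 1,4-addition places the C17 methyl on C8 and Mukaiyama dehydrogenation of the enolate regenerates the enone, now β-methylated; the transient C8 centre is erased.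

**Step 12**
Reactants: 20 (4S,4aR,8aR)-3,4a,8,8-tetramethyl-4-[(3R)-3-(TIPSOCH2)pent-4-en-1-yl]-4a,5,6,7,8,8a-hexahydronaphthalen-1(4H)-one
Product: 21 7α,8α-epoxy-6-ketone (the α-epoxide of 20 across C7–C8)
Conditions: 30% H2O2, NaOH (aq), MeOH, 0 °C to rt
Reagents that add atoms: hydrogen peroxide OO
Why: Weitz–Scheffer nucleophilic epoxidation touches only the enone, and hydroperoxide attacks C8 from the α face, anti to the adjacent C9 side chain and away from the C10 methyl, which fixes the C8–O bond α.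

**Step 13**
Reactants: 21 7α,8α-epoxy-6-ketone
Product: 23 (1R,2R,4S,4aR,8aS)-2,5,5,8a-tetramethyl-1-[(3R)-3-(TIPSOCH2)pent-4-en-1-yl]decahydronaphthalene-2,4-diol, via cis-epoxy alcohol 22 (not isolated)
Conditions: LiAlH4, THF, 0 to 50 °C; aqueous work-up
Reagents that add atoms: none
Why: Hydride reduces the ketone from the β face (anti to the epoxide oxygen and to C4), giving the 6α-alcohol, and then opens the epoxide by SN2 attack at the secondary C7, which leaves the tertiary 8α-alcohol (the regiochemistry of 1-methylcyclohexene oxide reductions).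

**Step 14**
Reactants: 23 (1R,2R,4S,4aR,8aS)-2,5,5,8a-tetramethyl-1-[(3R)-3-(TIPSOCH2)pent-4-en-1-yl]decahydronaphthalene-2,4-diol; 24 angelic acid
Product: 26 6-O-angelate of 23 (the TIPS ether of the target), via mixed anhydride 25 (not isolated)
Conditions: 24, 2,4,6-trichlorobenzoyl chloride, Et3N, toluene, rt; then 23, 80 °C
Reagents that add atoms: none
Why: Yamaguchi-type mixed-anhydride esterification without DMAP acylates only the secondary C6 hydroxyl (the tertiary C8 hydroxyl is inert) and avoids Z-to-E isomerisation of the angelate.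

**Step 15**
Reactants: 26 6-O-angelate TIPS ether
Product: 27 CNP0177054.1
Conditions: HF·pyridine, pyridine, THF, 0 °C to rt
Reagents that add atoms: none
Why: Buffered fluoride desilylation frees the primary C16 alcohol without touching the angelate, the tertiary alcohol or the alkenes.

**Compound list**
1 | (E)-but-2-ene-1,4-diol | OC/C=C/CO | starting material
2 | (E)-4-(triisopropylsilyloxy)but-2-en-1-ol | OC/C=C/CO[Si](C(C)C)(C(C)C)C(C)C | intermediate
3 | (E)-(4-bromobut-2-enyloxy)triisopropylsilane | BrC/C=C/CO[Si](C(C)C)(C(C)C)C(C)C | intermediate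
4 | 1-(2-bromoethyl)-4-methoxybenzene | COc1ccc(CCBr)cc1 | starting material
5 | [2-(4-methoxyphenyl)ethyl]magnesium bromide (Grignard reagent) | COc1ccc(CC[Mg]Br)cc1 | intermediate
6 | (R)-{[2-ethenyl-4-(4-methoxyphenyl)butyl]oxy}triisopropylsilane | C=C[C@H](CO[Si](C(C)C)(C(C)C)C(C)C)CCc1ccc(OC)cc1 | intermediate
7 | 1-methoxy-4-[(3R)-3-(TIPSOCH2)pent-4-en-1-yl]cyclohexa-1,4-diene | C=C[C@H](CO[Si](C(C)C)(C(C)C)C(C)C)CCC1=CCC(OC)=CC1 | intermediate
8 | 4-[(3R)-3-(TIPSOCH2)pent-4-en-1-yl]cyclohex-3-en-1-one | C=C[C@H](CO[Si](C(C)C)(C(C)C)C(C)C)CCC1=CCC(=O)CC1 | intermediate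
9 | (4S)-4-[(3R)-3-(TIPSOCH2)pent-4-en-1-yl]cyclohex-2-en-1-one | C=C[C@H](CO[Si](C(C)C)(C(C)C)C(C)C)CC[C@@H]1C=CC(=O)CC1 | intermediate
10 | lithium enolate of the 3,4-trans 3-methyl-4-alkylcyclohexanone (C5=C6 enolate) | C=C[C@H](CO[Si](C(C)C)(C(C)C)C(C)C)CC[C@@H]1[C@@H](C)C=C(O[Li])CC1 | intermediate
11 | (4S)-3-methyl-4-[(3R)-3-(TIPSOCH2)pent-4-en-1-yl]cyclohex-2-en-1-one | C=C[C@H](CO[Si](C(C)C)(C(C)C)C(C)C)CC[C@@H]1C(C)=CC(=O)CC1 | intermediate
12 | 5-bromo-2-methylpent-2-ene | CC(C)=CCCBr | starting material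
13 | 5-bromo-2-methoxy-2-methylpentane | COC(C)(C)CCCBr | intermediate
14 | (4-methoxy-4-methylpentyl)magnesium bromide (Grignard reagent) | COC(C)(C)CCC[Mg]Br | intermediate
15 | {[(3R,4S)-3-(4-methoxy-4-methylpentyl)-3-methyl-4-[(3R)-3-(TIPSOCH2)pent-4-en-1-yl]cyclohex-1-en-1-yl]oxy}trimethylsilane | C=C[C@H](CO[Si](C(C)C)(C(C)C)C(C)C)CC[C@@H]1[C@@](C)(CCCC(C)(C)OC)C=C(O[Si](C)(C)C)CC1 | intermediate
16 | (4S,4aR,8aR)-4a,8,8-trimethyl-4-[(3R)-3-(TIPSOCH2)pent-4-en-1-yl]octahydronaphthalen-1(2H)-one (cis-fused) | C=C[C@H](CO[Si](C(C)C)(C(C)C)C(C)C)CC[C@@H]1[C@@]2(C)CCCC(C)(C)[C@H]2C(=O)CC1 | intermediate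
17 | lithium enolate of 16 (C6–O, C6=C7) | C=C[C@H](CO[Si](C(C)C)(C(C)C)C(C)C)CC[C@@H]1[C@@]2(C)CCCC(C)(C)[C@H]2C(O[Li])=CC1 | intermediate
18 | (4S,4aR,8aR)-4a,8,8-trimethyl-4-[(3R)-3-(TIPSOCH2)pent-4-en-1-yl]-4a,5,6,7,8,8a-hexahydronaphthalen-1(4H)-one | C=C[C@H](CO[Si](C(C)C)(C(C)C)C(C)C)CC[C@@H]1[C@@]2(C)CCCC(C)(C)[C@H]2C(=O)C=C1 | intermediate
19 | lithium enolate after methyl addition to C8 (8α-methyl) | C=C[C@H](CO[Si](C(C)C)(C(C)C)C(C)C)CC[C@@H]1[C@@]2(C)CCCC(C)(C)[C@H]2C(O[Li])=C[C@H]1C | intermediate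
20 | (4S,4aR,8aR)-3,4a,8,8-tetramethyl-4-[(3R)-3-(TIPSOCH2)pent-4-en-1-yl]-4a,5,6,7,8,8a-hexahydronaphthalen-1(4H)-one | C=C[C@H](CO[Si](C(C)C)(C(C)C)C(C)C)CC[C@@H]1[C@@]2(C)CCCC(C)(C)[C@H]2C(=O)C=C1C | intermediate
21 | 7α,8α-epoxy-6-ketone derived from 20 | C=C[C@H](CO[Si](C(C)C)(C(C)C)C(C)C)CC[C@@H]1[C@@]2(C)CCCC(C)(C)[C@H]2C(=O)[C@H]3O[C@@]13C | intermediate
22 | 7α,8α-epoxy-6α-ol (cis-epoxy alcohol, formed as its alkoxyaluminate) | C=C[C@H](CO[Si](C(C)C)(C(C)C)C(C)C)CC[C@@H]1[C@@]2(C)CCCC(C)(C)[C@H]2[C@@H](O)[C@H]3O[C@@]13C | intermediate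
23 | (1R,2R,4S,4aR,8aS)-2,5,5,8a-tetramethyl-1-[(3R)-3-(TIPSOCH2)pent-4-en-1-yl]decahydronaphthalene-2,4-diol | C=C[C@H](CO[Si](C(C)C)(C(C)C)C(C)C)CC[C@@H]1[C@@]2(C)CCCC(C)(C)[C@H]2[C@@H](O)C[C@@]1(C)O | intermediate
24 | angelic acid, (Z)-2-methylbut-2-enoic acid | C/C=C(/C)C(=O)O | starting material
25 | angelic 2,4,6-trichlorobenzoic anhydride (mixed anhydride) | C/C=C(/C)C(=O)OC(=O)c1c(Cl)cc(Cl)cc1Cl | intermediate
26 | 6-O-angelate of 23 (TIPS ether of the target) | C=C[C@H](CO[Si](C(C)C)(C(C)C)C(C)C)CC[C@@H]1[C@@]2(C)CCCC(C)(C)[C@H]2[C@@H](OC(=O)/C(C)=C\C)C[C@@]1(C)O | intermediate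
27 | CNP0177054.1, (1R,2R,4S,4aR,8aS)-2-hydroxy-1-[(3R)-3-(hydroxymethyl)pent-4-en-1-yl]-2,5,5,8a-tetramethyldecahydronaphthalen-4-yl (Z)-2-methylbut-2-enoate | C=C[C@H](CO)CC[C@@H]1[C@@]2(C)CCCC(C)(C)[C@H]2[C@@H](OC(=O)/C(C)=C\C)C[C@@]1(C)O | target

**Totals and weak points**
Total: 15 steps. Longest linear sequence: 14 steps (compound 1 to 27 through steps 1–6 and 8–15; step 7 is a one-step side branch).

The three steps most likely to fail:

Step 9, the ring A closure. The cation may be lost by elimination, or the enol silane may be cleaved, before the congested C4–C5 bond forms.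

Step 13, the one-pot reduction and epoxide opening. The facial selectivity at C6 is predicted, not precedented on this ring system. The fallback separates the two events; it sets out from epoxy ketone 21 and comes back at diol 23. SmI2 (THF/MeOH, −90 °C) cleaves the C7–O bond next to the carbonyl and gives the β-hydroxy ketone F1 with the C8 carbinol untouched. Et2BOMe/NaBH4 (THF/MeOH, −78 °C, Narasaka–Prasad reduction) then reduces the boron chelate from its open β face to the syn 1,3-diol 23.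

Step 14, the angeloylation. The C6 hydroxyl is flanked by the gem-dimethyl carbon, and angelates isomerise to tiglates under forcing acylation. The fallback builds the Z alkene after the ester bond; it sets out from diol 23 and comes back at ester 26. 2-[Bis(2,2,2-trifluoroethoxy)phosphoryl]propanoic acid (DCC, DMAP, CH2Cl2) acylates O6 to give the phosphonopropionate ester F2 (mixture of epimers at the phosphonate carbon). Still–Gennari olefination with acetaldehyde (KHMDS, 18-crown-6, THF, −78 °C) then forms the Z trisubstituted alkene and gives 26.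

**Further compounds**
F1 | step 13 | 8α-hydroxy-6-ketone, (3R,4R,4aR,8aR)-3-hydroxy-3,4a,8,8-tetramethyl-4-[(3R)-3-(TIPSOCH2)pent-4-en-1-yl]octahydronaphthalen-1(2H)-one | C=C[C@H](CO[Si](C(C)C)(C(C)C)C(C)C)CC[C@@H]1[C@@]2(C)CCCC(C)(C)[C@H]2C(=O)C[C@@]1(C)O
F2 | step 14 | 6-O-{2-[bis(2,2,2-trifluoroethoxy)phosphoryl]propanoate} of 23 (epimers at the phosphonate carbon) | C=C[C@H](CO[Si](C(C)C)(C(C)C)C(C)C)CC[C@@H]1[C@@]2(C)CCCC(C)(C)[C@H]2[C@@H](OC(=O)C(C)P(=O)(OCC(F)(F)F)OCC(F)(F)F)C[C@@]1(C)O
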